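# Total synthesis of Volvaltrate B

**Retrosynthetic overview**
1. The target comes from esterifying the C11 primary allylic alcohol with (R)-2-isovaleryloxy-3-methylbutanoic acid. Before that, the C8 tertiary chlorohydrin is made by adding "ClCH2–M" to the C8 ketone of the cis-fused cyclopenta[c]pyran, from the convex face (the new step).
2. The enol-ether acylal pyran is closed after the cyclopentane by a biomimetic 1,5-dialdehyde cyclization, which also epimerizes C9 to the cis-fused bicycle. The 1,5-dialdehyde comes from hydroboration of an exocyclic methylene, debenzylation and double oxidation.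
3. The cyclopentane is made first. It comes from (S)-4-OTBS-cyclopentenone by α'-hydroxymethylation, Weitz–Scheffer epoxidation and SmI2 opening, which sets C7-OH. A vinylcerium 1,2-addition then sets the C5 tertiary alcohol together with the C4 unit.
4. Ring order: cyclopentane → dihydropyran (step 11) → C8 quaternary carbinol (step 15).

Assumptions (one line each):
- (S)-4-(TBSO)cyclopent-2-enone and (R)-2-hydroxy-3-methylbutanoic acid are commercially available.
- The anomeric acylation (step 12) favours the desired axial, convex-face C1 acylal; the minor anomer is separable.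

---

**Step 1**
Reactants: 1 (2-bromoprop-2-en-1-ol); 2 (TBDPSCl)
Product: 3 ((2-bromoallyl)oxy)(tert-butyl)diphenylsilane
Conditions: imidazole, DMF, 0→23 °C
Reagents that add atoms: TBDPSCl, CC(C)(C)[Si](Cl)(c1ccccc1)c1ccccc1 (adds TBDPS)
Why: Standard silylation of a primary alcohol makes the masked C4/C11 vinyl nucleophile precursor.

**Step 2**
Reactants: 4 ((S)-4-OTBS-cyclopent-2-enone); 5 (formaldehyde)
Product: 6 (trans-5-(hydroxymethyl)-4-OTBS-cyclopent-2-enone)
Conditions: LiHMDS, THF, −78 °C; then monomeric HCHO, −78→−40 °C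
Reagents that add atoms: formaldehyde, C=O (adds CH2O)
Why: Kinetic α'-enolate aldol (hydroxymethylation); the electrophile enters anti to the C8-OTBS, giving the trans product, and this C9 centre is temporary (it is epimerized in step 11).

**Step 3**
Reactants: 6; 7 (benzyl trichloroacetimidate)
Product: 8 (benzyl ether of 6)
Conditions: TfOH (cat.), CH2Cl2/cyclohexane, 0 °C
Reagents that add atoms: benzyl trichloroacetimidate, N=C(OCc1ccccc1)C(Cl)(Cl)Cl (adds Bn)
Why: Acid-catalysed benzylation avoids base-induced retro-aldol or elimination of the β-hydroxy ketone.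

**Step 4**
Reactants: 8; 9 (H2O2)
Product: 10 (α,β-epoxy ketone, epoxide oxygen on the face opposite OTBS)
Conditions: 30% H2O2, NaOH (cat.), MeOH, 0 °C
Reagents that add atoms: hydrogen peroxide, OO (adds O)
Why: Weitz–Scheffer epoxidation; HOO⁻ adds at C7 anti to the adjacent C8-OTBS, so the epoxide oxygen sits on the face that becomes C7-O "up".

**Step 5**
Reactants: 10
Product: 11 (β-hydroxy ketone, C7-OH up, C6 = CH2)
Conditions: SmI2, THF/MeOH, −78 °C
Reagents that add atoms: none (only H added)
Why: SmI2 reductive cleavage of the α-C–O bond of an α,β-epoxy ketone leaves the C7–O bond, and therefore its configuration, untouched.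

**Step 6**
Reactants: 11; 3 (converted to the vinylcerium reagent)
Product: 12 (C5 tertiary alcohol carrying the C4(=CH2)CH2OTBDPS unit)
Conditions: 3, t-BuLi, THF, −78 °C; CeCl3; then 11, −78 °C
Reagents that add atoms: 3, C=C(Br)CO[Si](c1ccccc1)(c1ccccc1)C(C)(C)C (supplies C(=CH2)CH2OTBDPS)
Why: Imamoto-type organocerium 1,2-addition (the free C7-OH is consumed as its cerium alkoxide) attacks the C5 ketone anti to the C9-CH2OBn and the C7 cerium alkoxide, giving C5-OH up and C4 down, the configuration needed at C5.

**Step 7**
Reactants: 12; 13 (Ac2O)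
Product: 14 (C7 acetate)
Conditions: Ac2O, Et3N, DMAP (cat.), CH2Cl2, 0 °C
Reagents that add atoms: acetic anhydride, CC(=O)OC(C)=O (adds Ac)
Why: Chemoselective acylation of the secondary C7-OH over the tertiary C5-OH; no ketone remains, so β-elimination is impossible.

**Step 8**
Reactants: 14; 15 (9-BBN)
Product: 16 (primary alcohol at C3)
Conditions: 9-BBN, THF, 0→23 °C; then NaBO3·4H2O, THF/H2O, 23 °C
Reagents that add atoms: 9-BBN, B1C2CCCC1CCC2 (boron is removed in the work-up); hydrogen peroxide (compound 9) released from sodium perborate, OO (adds OH)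
Why: Anti-Markovnikov hydroboration–oxidation of the 1,1-disubstituted alkene, with buffered perborate oxidation so the acetate survives; the new C4 centre is irrelevant because C4 later becomes sp2.

**Step 9**
Reactants: 16
Product: 17 (C1 and C3 diol)
Conditions: H2 (1 atm), Pd(OH)2/C, EtOAc, 23 °C
Reagents that add atoms: none (H2)
Why: Hydrogenolysis of the benzyl ether is safe here because no alkene remains.

**Step 10**
Reactants: 17
Product: 18 (1,5-dialdehyde)
Conditions: Dess–Martin periodinane, NaHCO3, CH2Cl2, 0→23 °C
Reagents that add atoms: none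
Why: Dess–Martin oxidation of both primary alcohols under buffered, non-epimerizing conditions.

**Step 11**
Reactants: 18
Product: 19 (bicyclic enol-ether lactol, C1 anomer mixture, cis-fused, C9-H up)
Conditions: PPTS (0.2 equiv), CH2Cl2, 23 °C
Reagents that add atoms: none (isomerization)
Why: Biomimetic iridodial-type ring–chain tautomerization, in which the C3 enol oxygen closes onto C1 while enolization of the C1 aldehyde epimerizes C9, so the irreversible cis-fused ring closure drains the mixture to the required configuration.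

**Step 12**
Reactants: 19; 20 (isovaleryl chloride)
Product: 21 (C1 isovalerate acylal)
Conditions: isovaleryl chloride, pyridine, CH2Cl2, −20→0 °C
Reagents that add atoms: isovaleryl chloride, CC(C)CC(=O)Cl (adds isovaleryl)
Why: Anomeric acylation of the lactol proceeds under Curtin–Hammett control through ring-chain equilibration, favouring the axial, convex-face acylal, while the tertiary alcohol stays untouched.

**Step 13**
Reactants: 21
Product: 22 (C8 secondary alcohol)
Conditions: HF·pyridine, pyridine, THF, 0→23 °C
Reagents that add atoms: none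
Why: Buffered fluoride removes the secondary TBS ether while the TBDPS ether, acetate and acylal survive.

**Step 14**
Reactants: 22
Product: 23 (C8 ketone)
Conditions: Dess–Martin periodinane, NaHCO3, CH2Cl2, 23 °C
Reagents that add atoms: none
Why: Mild, buffered oxidation to the ketone leaves the enol ether, the acylal and the tertiary C5-OH intact.

**Step 15**
Reactants: 23; 24 (ClCH2I)
Product: 25 (C8 tertiary chlorohydrin, OH down, CH2Cl up)
Conditions: ICH2Cl (5 equiv), MeLi·LiBr (4.5 equiv), anhydrous CeCl3 (5 equiv), THF, −78 °C; quench sat. NH4Cl at −78 °C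
Reagents that add atoms: chloroiodomethane, ClCI (adds CH2Cl)
Why: Proposed new method: in situ I/Li exchange of ICH2Cl in the presence of CeCl3 and the ketone should give a chloromethylcerium carbenoid, ClCH2–CeCl2 (one equivalent of base first converts the C5-OH to its alkoxide), that is less basic and more persistent than LiCH2Cl. This should suppress carbene formation, C9 enolization (with β-elimination of the acylal) and attack on the acylal and acetate, and deliver CH2Cl to the convex face, anti to the concave pyran ring and guided by the C5 cerium alkoxide. The closest known chemistry is Imamoto organocerium additions to enolizable ketones combined with Barluenga/Matteson LiCH2Cl chlorohydrin formation.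

**Step 16**
Reactants: 25
Product: 26 (C11 allylic primary alcohol)
Conditions: TBAF, AcOH, THF, 0 °C
Reagents that add atoms: none
Why: Acetic-acid-buffered fluoride removes the primary TBDPS ether without closing the chlorohydrin to the epoxide.

**Step 17**
Reactants: 27 ((R)-2-hydroxy-3-methylbutanoic acid); 20 (isovaleryl chloride)
Product: 28 ((R)-2-(isovaleryloxy)-3-methylbutanoic acid)
Conditions: isovaleryl chloride (2.2 equiv), pyridine, CH2Cl2, 0 °C; then H2O, 23 °C
Reagents that add atoms: isovaleryl chloride, CC(C)CC(=O)Cl (adds isovaleryl); water, O (hydrolyses the mixed anhydride back to the free carboxylic acid)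
Why: O-Acylation of the hydroxy acid gives the ester plus a mixed carboxylic anhydride, and aqueous hydrolysis of that anhydride at either carbonyl returns the free acid and isovaleric acid, leaving the (R)-centre untouched.

**Step 18**
Reactants: 26; 28
Product: 29 (Volvaltrate B)
Conditions: EDC·HCl, DMAP, CH2Cl2, 0 °C
Reagents that add atoms: 28, CC(C)CC(=O)O[C@@H](C(=O)O)C(C)C (adds the acyl group)
Why: Steglich esterification at the unhindered primary C11-OH, with the tertiary C5 and C8 alcohols unreactive.

---

**Compound list**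

1 | 2-bromoprop-2-en-1-ol | C=C(Br)CO | starting material
2 | tert-butylchlorodiphenylsilane | CC(C)(C)[Si](Cl)(c1ccccc1)c1ccccc1 | starting material
3 | 2-bromoallyl TBDPS ether | C=C(Br)CO[Si](c1ccccc1)(c1ccccc1)C(C)(C)C | intermediate
4 | (S)-4-TBSO-cyclopent-2-en-1-one | O=C1C=C[C@@H](O[Si](C)(C)C(C)(C)C)C1 | starting material
5 | formaldehyde | C=O | starting material
6 | trans-5-(hydroxymethyl)-4-OTBS-cyclopentenone | O=C1C=C[C@@H](O[Si](C)(C)C(C)(C)C)[C@@H]1CO | intermediate
7 | benzyl trichloroacetimidate | N=C(OCc1ccccc1)C(Cl)(Cl)Cl | starting material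
8 | benzyl ether of 6 | O=C1C=C[C@@H](O[Si](C)(C)C(C)(C)C)[C@@H]1COCc1ccccc1 | intermediate
9 | hydrogen peroxide | OO | starting material
10 | epoxy ketone | O=C1[C@@H]2O[C@@H]2[C@@H](O[Si](C)(C)C(C)(C)C)[C@@H]1COCc1ccccc1 | intermediate
11 | β-hydroxy ketone (C7-OH) | O=C1C[C@H](O)[C@@H](O[Si](C)(C)C(C)(C)C)[C@@H]1COCc1ccccc1 | intermediate
12 | C5 tertiary alcohol, C4 vinyl unit | C=C(CO[Si](c2ccccc2)(c2ccccc2)C(C)(C)C)[C@@]1(O)C[C@H](O)[C@@H](O[Si](C)(C)C(C)(C)C)[C@@H]1COCc1ccccc1 | intermediate
13 | acetic anhydride | CC(=O)OC(C)=O | starting material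
14 | C7 acetate | C=C(CO[Si](c2ccccc2)(c2ccccc2)C(C)(C)C)[C@@]1(O)C[C@H](OC(C)=O)[C@@H](O[Si](C)(C)C(C)(C)C)[C@@H]1COCc1ccccc1 | intermediate
15 | 9-BBN | B1C2CCCC1CCC2 | starting material
16 | C3 primary alcohol (C4 epimeric) | OCC(CO[Si](c2ccccc2)(c2ccccc2)C(C)(C)C)[C@@]1(O)C[C@H](OC(C)=O)[C@@H](O[Si](C)(C)C(C)(C)C)[C@@H]1COCc1ccccc1 | intermediate
17 | C1/C3 diol | OCC(CO[Si](c2ccccc2)(c2ccccc2)C(C)(C)C)[C@@]1(O)C[C@H](OC(C)=O)[C@@H](O[Si](C)(C)C(C)(C)C)[C@@H]1CO | intermediate
18 | 1,5-dialdehyde | O=CC(CO[Si](c2ccccc2)(c2ccccc2)C(C)(C)C)[C@@]1(O)C[C@H](OC(C)=O)[C@@H](O[Si](C)(C)C(C)(C)C)[C@@H]1C=O | intermediate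
19 | bicyclic lactol (C1 anomer mixture) | CC(=O)O[C@H]1C[C@]2(O)C(CO[Si](c3ccccc3)(c3ccccc3)C(C)(C)C)=COC(O)[C@@H]2[C@@H]1O[Si](C)(C)C(C)(C)C | intermediate
20 | isovaleryl chloride | CC(C)CC(=O)Cl | starting material
21 | C1 isovalerate acylal | CC(=O)O[C@H]1C[C@]2(O)C(CO[Si](c3ccccc3)(c3ccccc3)C(C)(C)C)=CO[C@@H](OC(=O)CC(C)C)[C@@H]2[C@@H]1O[Si](C)(C)C(C)(C)C | intermediate
22 | C8 secondary alcohol | CC(=O)O[C@H]1C[C@]2(O)C(CO[Si](c3ccccc3)(c3ccccc3)C(C)(C)C)=CO[C@@H](OC(=O)CC(C)C)[C@@H]2[C@@H]1O | intermediate
23 | C8 ketone | CC(=O)O[C@H]1C[C@]2(O)C(CO[Si](c3ccccc3)(c3ccccc3)C(C)(C)C)=CO[C@@H](OC(=O)CC(C)C)[C@@H]2C1=O | intermediate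
24 | chloroiodomethane | ClCI | starting material
25 | C8 chlorohydrin, C11-OTBDPS | CC(=O)O[C@H]1C[C@]2(O)C(CO[Si](c3ccccc3)(c3ccccc3)C(C)(C)C)=CO[C@@H](OC(=O)CC(C)C)[C@@H]2[C@@]1(O)CCl | intermediate
26 | C11 primary alcohol | CC(=O)O[C@H]1C[C@]2(O)C(CO)=CO[C@@H](OC(=O)CC(C)C)[C@@H]2[C@@]1(O)CCl | intermediate
27 | (R)-2-hydroxy-3-methylbutanoic acid | CC(C)[C@@H](O)C(=O)O | starting material
28 | (R)-2-(isovaleryloxy)-3-methylbutanoic acid | CC(C)CC(=O)O[C@@H](C(=O)O)C(C)C | intermediate
29 | Volvaltrate B | CC(=O)O[C@H]1C[C@]2(O)C(COC(=O)[C@H](OC(=O)CC(C)C)C(C)C)=CO[C@@H](OC(=O)CC(C)C)[C@@H]2[C@@]1(O)CCl | target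

---

**Totals:** 18 steps in total, including two reagent-preparation steps (steps 1 and 17). The longest linear sequence is 16 steps, running from 4 through steps 2–16 and 18.

**Three steps most likely to fail**
1. **Step 15 (the new ClCH2–CeCl2 addition).** Facial selectivity or chemoselectivity may be poor; the β-acyloxy ketone 23 can also eliminate isovalerate.
   - Fallback: Corey–Chaykovsky epoxidation of 23 (Me3S⁺I⁻, NaH, DMSO/THF) to the spiro-epoxide, then anhydrous MgCl2 in THF at 23 °C. Chloride attacks the unhindered CH2 terminus, so C8 keeps its configuration and free HCl is avoided. The epoxide diastereomers are separated first.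
2. **Step 11 (dialdehyde cyclization with C9 epimerization).** Competing β-elimination of OTBDPS or the C5-OH from the C3 aldehyde may occur.
   - Fallback: in step 6 add the lithium enolate of methyl 3,3-dimethoxypropanoate (C4–C3–C11 unit, C11 as ester) instead of the vinylcerium. The resulting formylacetate then closes cleanly in the classical Tietze-type iridoid closure. Lactol silylation and DIBAL reduction of the ester follow, with the acylations delayed to the end.
3. **Step 6 (C5 facial selectivity).** The 1,3-syn C8-OTBS may erode the expected down-face attack.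
   - Fallback: reorder so the C5 addition is done on the C9-unsubstituted β-hydroxy ketone from steps 4–5. C8 is oxidized, C9 is then formylated (HCO2Et, NaH) to install C1, and C9 is set by the step-11 epimerization.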